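In a one-step world, the X that goes turns up as Z; the teal flask at 144 h shows X 0.5 % and Z 56.7 %, so its books do not balance.

| setting | teal | violet | flask |
|---|---|---|---|
| X | 0.10 M | 0.10 M | 0.10 M |
| J | 0.11 M | 0.11 M | 0.110 M |
| temperature | −20 °C | −35 °C | −20 °C |
| remark | the very flask that is asked about, followed so far | run made earlier |  |
| time |  |  | 8.0 d |

| run | time / h | Z / % | X / % |
|---|---|---|---|
| teal | 12.0 | 43.5 | 26.9 |
| teal | 30.0 | 51.7 | 11.4 |
| teal | 72.0 | 57.9 | 4.1 |
| teal | 144 | 56.7 | 0.5 |
| violet | 25.0 | 31.4 | 58.3 |
| violet | 60.0 | 35.8 | 36.4 |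
| violet | 144 | 26.4 | 16.6 |
| violet | 288 | 17.7 | 6.7 |

(readings scatter by 1 percentage point)

- larch: at 8.0 d raise the temperature by 15 K, then wait 8.0 d
- ash: at 8.0 d take out 90 % of the Z then present, then wait 8.0 d
- cedar: change nothing and wait 8.0 d more
- maple: at 8.0 d add J, 100 % of the amount charged, then wait 8.0 d

- Z taken out counts as made
- additions bring no volume worth counting

- Z, in percent of the X first charged, at 8.0 d
- the option that brings most further Z ("none" if no option brings more than 2 percentage points) (larch / ash / cedar / maple / none)
- Z present, with what was taken out counted in, in percent of the X first charged, after ash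
- Z present, with what was taken out counted in, in percent of the X first charged, after cedar

We keep a ledger for X, the limiting reagent, with cX = 0.10 M against cJ = 0.110 M. Each teal reading books X, Z and a gap that neither accounts for. Gap over Z reads 0.680 at 12.0 h and 0.755 at 144 h, while Z climbs, so we take gap and Z as one pool that divides at a fixed ratio. We pool the four readings into the parking ratio, summed gap over summed Z, 0.702.

The remaining X is the small correction. Its last reading is worth 0.29 percentage points of Z, so we book Z at 8.0 d as 58.5 %. Cedar shares out that scrap and reaches 58.8 %; maple has the same scrap to work on, and the margin is 2 points. Ash removes 90 % of Z, the remaining pool of 47.4 % divides again, and the total comes to 80.5 %.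

Violet's last reading gives a ratio of 4.27, still climbing. Larch's 15 K matches the step from −35 °C to −20 °C, so we apply the same factor once more: the ratio becomes 0.115 and Z 89.7 %. That gain of 31 points beats ash's 22 points, so we choose larch.

The forecast gives 57.3 %, 79.5 % after ash and 57.4 % after cedar, each below ours, and also picks larch, on the ground that “Loss that grows on cooling suggests reversible, exothermic storage”.

The flask gives 59.2 %, 80.4 % after ash and 59.4 % after cedar. Its best option is larch, with 29 points against 21 points for ash, while cedar brings 0.16 points and maple 0.17 points.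

    X + J ⇌ L (K = 5.87 M⁻¹, k = 5.32 × 10⁻⁴ M⁻¹ s⁻¹, Ea = 68.0 kJ mol⁻¹, ΔH = −69.0 kJ mol⁻¹)
    Z ⇌ G (K = 0.650, k = 5.49 × 10⁻⁵ s⁻¹, Ea = 83.0 kJ mol⁻¹, ΔH = −68.0 kJ mol⁻¹)
    L → Q (k = 3.33 × 10⁻⁵ s⁻¹, Ea = 85.0 kJ mol⁻¹)
    L → Z (k = 0.00164 s⁻¹, Ea = 68.0 kJ mol⁻¹)
    (constants at −20 °C)

The gap in the flask is G, 38.5 % at 192 h, plus Q, 1.98 %. Z and G relax with a half-life of 1.38 h, short against 8.0 d: thermodynamic control of the split between them. The neighbouring flask, kept at −5 °C from the start, tests the same reckoning: −20 °C ratio squared over the violet one gives 0.115, hence Z 89.7 %. That flask ends with X 0 %, G 9.34 %, Q 3.09 % and Z 87.6 %.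

(All runs were generated by integration for substances that don't exist; the scatter is artificial.)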